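The two prenyl C–C bonds are traced back to oxygen. C3' of ring A lies ortho to O4' and C5 of ring B lies ortho to O4, so each C-prenyl bond is disconnected to an aryl 1,1-dimethylallyl ether. Heating bis(ether) 11, a fully MOM-capped dihydrochalcone, should form the C3'–CH2 and C5–CH2 bonds by two aromatic Claisen shifts in one operation and release only the 4'- and 4-phenols. Precursor 11 comes from two O-alkylated, MOM-protected fragments joined by Claisen–Schmidt condensation and [(Ph3P)CuH]6 conjugate reduction. Afterwards O4' is masked, O4 is methylated and all MOM groups are removed.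

Key step: step 9

Remark on the chemistry: the target is achiral, so the only stereochemical element on the route is the E-alkene of chalcone 10, which step 8 erases; commercial 1 (often sold as the monohydrate) is assumed to be dried before use.

Step 1
Reactants: 1 2',4',6'-trihydroxyacetophenone; 2 3-chloro-3-methylbut-1-yne
Product: 3 1-[2,6-dihydroxy-4-(2-methylbut-3-yn-2-yloxy)phenyl]ethanone
Conditions: 2 (1.1 equiv), K2CO3 (1.1 equiv), KI (0.1 equiv), CuI (2 mol %), acetone, 50 °C
Reagents that add atoms: none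
Why: Copper-catalysed propargylic etherification (Williamson-type O-alkylation of a phenoxide by a tertiary propargylic chloride); O4 is the most acidic hydroxyl and the only one not hydrogen-bonded to the acetyl carbonyl, so about one equivalent of base and of 2 should alkylate it alone.

Step 2
Reactants: 3 1-[2,6-dihydroxy-4-(2-methylbut-3-yn-2-yloxy)phenyl]ethanone
Product: 4 1-[2,6-bis(methoxymethoxy)-4-(2-methylbut-3-yn-2-yloxy)phenyl]ethanone
Conditions: NaH (2.3 equiv), MOMCl (2.5 equiv), THF/DMF, 0 °C to rt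
Reagents that add atoms: chloromethyl methyl ether (MOMCl), COCCl
Why: Williamson-type MOM etherification; NaH ionises both phenols, including the hydrogen-bonded one that weaker bases leave, while the far less acidic alkyne C–H and methyl ketone are spared by the small excess of base at 0 °C.

Step 3
Reactants: 4 1-[2,6-bis(methoxymethoxy)-4-(2-methylbut-3-yn-2-yloxy)phenyl]ethanone
Product: 5 1-[2,6-bis(methoxymethoxy)-4-(2-methylbut-3-en-2-yloxy)phenyl]ethanone
Conditions: H2 (1 atm), 5% Pd/CaCO3 poisoned with Pb(OAc)2, quinoline, EtOAc, rt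
Reagents that add atoms: none
Why: Lindlar semihydrogenation stops at the vinyl group because the poisoned palladium surface binds the alkyne far more strongly than the alkene, and the aryl ketone, MOM acetals and tertiary ether are inert to it.

Step 4
Reactants: 6 3,4-dihydroxybenzaldehyde; 2 3-chloro-3-methylbut-1-yne
Product: 7 3-hydroxy-4-(2-methylbut-3-yn-2-yloxy)benzaldehyde
Conditions: 2 (1.1 equiv), K2CO3 (1.05 equiv), KI (0.1 equiv), CuI (2 mol %), acetone, 50 °C
Reagents that add atoms: none
Why: The same copper-catalysed propargylic etherification; the 4-OH, para to the formyl group, is the more acidic hydroxyl of the catechol, so with limiting base its phenoxide forms and reacts selectively.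

Step 5
Reactants: 7 3-hydroxy-4-(2-methylbut-3-yn-2-yloxy)benzaldehyde
Product: 8 3-(methoxymethoxy)-4-(2-methylbut-3-yn-2-yloxy)benzaldehyde
Conditions: MOMCl (1.3 equiv), K2CO3, acetone, 0 °C to rt
Reagents that add atoms: chloromethyl methyl ether (MOMCl), COCCl
Why: Williamson-type MOM etherification of the single remaining phenol under mild carbonate conditions that leave the aldehyde and the alkyne alone.

Step 6
Reactants: 8 3-(methoxymethoxy)-4-(2-methylbut-3-yn-2-yloxy)benzaldehyde
Product: 9 3-(methoxymethoxy)-4-(2-methylbut-3-en-2-yloxy)benzaldehyde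
Conditions: H2 (1 atm), 5% Pd/CaCO3 poisoned with Pb(OAc)2, quinoline, EtOAc, rt
Reagents that add atoms: none
Why: Lindlar semihydrogenation as in step 3; the aromatic aldehyde is not reduced on the poisoned catalyst, and hydrogen uptake is stopped after one equivalent.

Step 7
Reactants: 5 1-[2,6-bis(methoxymethoxy)-4-(2-methylbut-3-en-2-yloxy)phenyl]ethanone; 9 3-(methoxymethoxy)-4-(2-methylbut-3-en-2-yloxy)benzaldehyde
Product: 10 (2E)-1-[2,6-bis(methoxymethoxy)-4-(2-methylbut-3-en-2-yloxy)phenyl]-3-[3-(methoxymethoxy)-4-(2-methylbut-3-en-2-yloxy)phenyl]prop-2-en-1-one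
Conditions: KOH (50% aq.), EtOH, 0 °C to rt
Reagents that add atoms: none
Why: Claisen–Schmidt (crossed aldol) condensation; only ketone 5 is enolisable, aldehyde 9 cannot self-condense, E1cB dehydration gives the favoured E-enone, and all ethers are stable to base at room temperature, well below the onset of the Claisen shift.

Step 8
Reactants: 10 (2E)-1-[2,6-bis(methoxymethoxy)-4-(2-methylbut-3-en-2-yloxy)phenyl]-3-[3-(methoxymethoxy)-4-(2-methylbut-3-en-2-yloxy)phenyl]prop-2-en-1-one
Product: 11 1-[2,6-bis(methoxymethoxy)-4-(2-methylbut-3-en-2-yloxy)phenyl]-3-[3-(methoxymethoxy)-4-(2-methylbut-3-en-2-yloxy)phenyl]propan-1-one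
Conditions: [(Ph3P)CuH]6 (0.4 equiv), degassed H2O (5 equiv), toluene, rt, Ar
Reagents that add atoms: none
Why: Conjugate (1,4-) reduction with Stryker's reagent; hydride goes to the β-carbon of the enone only, water protonates the copper enolate, and the isolated terminal alkenes, the MOM acetals and the ketone are not touched.

Step 9
Reactants: 11 1-[2,6-bis(methoxymethoxy)-4-(2-methylbut-3-en-2-yloxy)phenyl]-3-[3-(methoxymethoxy)-4-(2-methylbut-3-en-2-yloxy)phenyl]propan-1-one
Product: 12 1-[4-hydroxy-2,6-bis(methoxymethoxy)-3-(3-methylbut-2-en-1-yl)phenyl]-3-[4-hydroxy-3-(methoxymethoxy)-5-(3-methylbut-2-en-1-yl)phenyl]propan-1-one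
Conditions: PhNEt2, 160 °C, Ar
Reagents that add atoms: none
Why: Each aryl 2-methylbut-3-en-2-yl ether undergoes a concerted, suprafacial [3,3] sigmatropic shift through a chair-like six-membered transition state in which the terminal vinyl CH2 bonds to the ring carbon ortho to the ether oxygen (C3' on ring A, C5 on ring B) while the O–C(CH3)2 bond breaks, and the resulting 6-prenylcyclohexa-2,4-dienone enolises at once to the phenol. The closest known reaction is the thermal aromatic Claisen rearrangement of aryl 1,1-dimethylallyl ethers to ortho-prenylphenols, applied here at two electronically independent sites, with the geminal methyl groups lowering the barrier so that about 160 °C should suffice. No ring is closed and no stereocentre arises, and because the new trisubstituted alkene carries two identical methyl groups there is no alkene geometry to control. The step needs regioselectivity, which the substrate fixes: ring A is symmetric so C3' and C5' are the same position, on ring B only C5 is an open ortho carbon because C3 carries the MOM ether, and both para carbons (C1', C1) are substituted so no para migration can follow. It also needs the released phenols to survive, which the weakly basic amine solvent secures by scavenging traces of acid that would ionise the tertiary ethers or close chromans, while every other oxygen stays capped as a thermally stable MOM acetal.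

Step 10
Reactants: 12 1-[4-hydroxy-2,6-bis(methoxymethoxy)-3-(3-methylbut-2-en-1-yl)phenyl]-3-[4-hydroxy-3-(methoxymethoxy)-5-(3-methylbut-2-en-1-yl)phenyl]propan-1-one
Product: 13 3-[4-hydroxy-3-(methoxymethoxy)-5-(3-methylbut-2-en-1-yl)phenyl]-1-[2,4,6-tris(methoxymethoxy)-3-(3-methylbut-2-en-1-yl)phenyl]propan-1-one
Conditions: MOMCl (1.05 equiv), K2CO3 (1.1 equiv), acetone, 0 °C
Reagents that add atoms: chloromethyl methyl ether (MOMCl), COCCl
Why: Site-selective Williamson-type MOM etherification; the ring A 4'-OH is para to the ketone, meta to two oxygens and has one ortho substituent, whereas the ring B 4-OH is less acidic and flanked by OMOM and prenyl, so limiting carbonate and MOMCl in the cold should cap O4' first.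

Step 11
Reactants: 13 3-[4-hydroxy-3-(methoxymethoxy)-5-(3-methylbut-2-en-1-yl)phenyl]-1-[2,4,6-tris(methoxymethoxy)-3-(3-methylbut-2-en-1-yl)phenyl]propan-1-one
Product: 14 3-[4-methoxy-3-(methoxymethoxy)-5-(3-methylbut-2-en-1-yl)phenyl]-1-[2,4,6-tris(methoxymethoxy)-3-(3-methylbut-2-en-1-yl)phenyl]propan-1-one
Conditions: MeI (3 equiv), K2CO3, DMF, rt
Reagents that add atoms: iodomethane (MeI), CI
Why: Williamson O-methylation of the only remaining phenol; K2CO3 is too weak to enolise the ketone, so C-methylation is not expected.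

Step 12
Reactants: 14 3-[4-methoxy-3-(methoxymethoxy)-5-(3-methylbut-2-en-1-yl)phenyl]-1-[2,4,6-tris(methoxymethoxy)-3-(3-methylbut-2-en-1-yl)phenyl]propan-1-one
Product: 15 3-[3-hydroxy-4-methoxy-5-(3-methylbut-2-en-1-yl)phenyl]-1-[2,4,6-trihydroxy-3-(3-methylbut-2-en-1-yl)phenyl]propan-1-one (3,2',4',6'-tetrahydroxy-4-methoxy-3',5-diprenyldihydrochalcone)
Conditions: HCl (1.25 M in MeOH), 0 °C to rt
Reagents that add atoms: none
Why: Acid-catalysed acetal exchange with methanol frees all four phenols as dimethoxymethane is formed; dilute anhydrous acid at or below room temperature is chosen because aryl MOM ethers should cleave faster than the ring A ortho-prenyl phenol cyclises to a chroman, and the ring B prenyl has no free ortho hydroxyl.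

Compound list
1 | 2',4',6'-trihydroxyacetophenone | CC(=O)c1c(O)cc(O)cc1O | starting material
2 | 3-chloro-3-methylbut-1-yne | C#CC(C)(C)Cl | starting material
3 | 1-[2,6-dihydroxy-4-(2-methylbut-3-yn-2-yloxy)phenyl]ethanone | CC(=O)c1c(O)cc(OC(C)(C)C#C)cc1O | intermediate
4 | 1-[2,6-bis(methoxymethoxy)-4-(2-methylbut-3-yn-2-yloxy)phenyl]ethanone | CC(=O)c1c(OCOC)cc(OC(C)(C)C#C)cc1OCOC | intermediate
5 | 1-[2,6-bis(methoxymethoxy)-4-(2-methylbut-3-en-2-yloxy)phenyl]ethanone | CC(=O)c1c(OCOC)cc(OC(C)(C)C=C)cc1OCOC | intermediate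
6 | 3,4-dihydroxybenzaldehyde | O=Cc1ccc(O)c(O)c1 | starting material
7 | 3-hydroxy-4-(2-methylbut-3-yn-2-yloxy)benzaldehyde | O=Cc1ccc(OC(C)(C)C#C)c(O)c1 | intermediate
8 | 3-(methoxymethoxy)-4-(2-methylbut-3-yn-2-yloxy)benzaldehyde | O=Cc1ccc(OC(C)(C)C#C)c(OCOC)c1 | intermediate
9 | 3-(methoxymethoxy)-4-(2-methylbut-3-en-2-yloxy)benzaldehyde | O=Cc1ccc(OC(C)(C)C=C)c(OCOC)c1 | intermediate
10 | (2E)-1-[2,6-bis(methoxymethoxy)-4-(2-methylbut-3-en-2-yloxy)phenyl]-3-[3-(methoxymethoxy)-4-(2-methylbut-3-en-2-yloxy)phenyl]prop-2-en-1-one | COCOc1cc(OC(C)(C)C=C)cc(OCOC)c1C(=O)/C=C/c1ccc(OC(C)(C)C=C)c(OCOC)c1 | intermediate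
11 | 1-[2,6-bis(methoxymethoxy)-4-(2-methylbut-3-en-2-yloxy)phenyl]-3-[3-(methoxymethoxy)-4-(2-methylbut-3-en-2-yloxy)phenyl]propan-1-one | COCOc1cc(OC(C)(C)C=C)cc(OCOC)c1C(=O)CCc1ccc(OC(C)(C)C=C)c(OCOC)c1 | intermediate
12 | 1-[4-hydroxy-2,6-bis(methoxymethoxy)-3-(3-methylbut-2-en-1-yl)phenyl]-3-[4-hydroxy-3-(methoxymethoxy)-5-(3-methylbut-2-en-1-yl)phenyl]propan-1-one | COCOc1cc(O)c(CC=C(C)C)c(OCOC)c1C(=O)CCc1cc(CC=C(C)C)c(O)c(OCOC)c1 | intermediate
13 | 3-[4-hydroxy-3-(methoxymethoxy)-5-(3-methylbut-2-en-1-yl)phenyl]-1-[2,4,6-tris(methoxymethoxy)-3-(3-methylbut-2-en-1-yl)phenyl]propan-1-one | COCOc1cc(OCOC)c(CC=C(C)C)c(OCOC)c1C(=O)CCc1cc(CC=C(C)C)c(O)c(OCOC)c1 | intermediate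
14 | 3-[4-methoxy-3-(methoxymethoxy)-5-(3-methylbut-2-en-1-yl)phenyl]-1-[2,4,6-tris(methoxymethoxy)-3-(3-methylbut-2-en-1-yl)phenyl]propan-1-one | COCOc1cc(OCOC)c(CC=C(C)C)c(OCOC)c1C(=O)CCc1cc(CC=C(C)C)c(OC)c(OCOC)c1 | intermediate
15 | 3-[3-hydroxy-4-methoxy-5-(3-methylbut-2-en-1-yl)phenyl]-1-[2,4,6-trihydroxy-3-(3-methylbut-2-en-1-yl)phenyl]propan-1-one | COc1c(O)cc(CCC(=O)c2c(O)cc(O)c(CC=C(C)C)c2O)cc1CC=C(C)C | target

Total step count: 12. Longest linear sequence: 9 steps (steps 1–3 or 4–6, then 7–12).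

Steps most likely to fail

Step 10. The MOM group may fail to discriminate between the two phenols of 12, with protection also reaching the ring B oxygen or both oxygens, so that the later methylation lands on the wrong site. The fallback sets out from 12 and uses steric control by acylation. Pivaloyl chloride (1.0 equiv), Et3N, CH2Cl2, −20 °C should acylate only the singly flanked ring A phenol and give 4-{3-[4-hydroxy-3-(methoxymethoxy)-5-(3-methylbut-2-en-1-yl)phenyl]propanoyl}-3,5-bis(methoxymethoxy)-2-(3-methylbut-2-en-1-yl)phenyl 2,2-dimethylpropanoate F1, since the bulky acyl chloride cannot easily reach the doubly ortho-substituted ring B hydroxyl. MeI and K2CO3 in acetone then methylate O4 to give 4-{3-[4-methoxy-3-(methoxymethoxy)-5-(3-methylbut-2-en-1-yl)phenyl]propanoyl}-3,5-bis(methoxymethoxy)-2-(3-methylbut-2-en-1-yl)phenyl 2,2-dimethylpropanoate F2. K2CO3 in MeOH removes the pivalate to give 1-[4-hydroxy-2,6-bis(methoxymethoxy)-3-(3-methylbut-2-en-1-yl)phenyl]-3-[4-methoxy-3-(methoxymethoxy)-5-(3-methylbut-2-en-1-yl)phenyl]propan-1-one F3. Methanolic HCl as in step 12 then brings the sequence back to the route at target 15.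

Step 9. In the fully assembled molecule the tertiary allyl ethers may fragment with loss of isoprene, one ring may lag behind the other, or the freed ortho-prenyl phenols may cyclise during prolonged heating. The fallback runs one sigmatropic shift per fragment, before the fragments are joined, and sets out from 5 and 9.
- Ring A: heating 5 in PhNEt2 should give 1-[4-hydroxy-2,6-bis(methoxymethoxy)-3-(3-methylbut-2-en-1-yl)phenyl]ethanone F4, which MOMCl and K2CO3 convert to 1-[2,4,6-tris(methoxymethoxy)-3-(3-methylbut-2-en-1-yl)phenyl]ethanone F5.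
- Ring B: heating 9 in the same way should give 4-hydroxy-3-(methoxymethoxy)-5-(3-methylbut-2-en-1-yl)benzaldehyde F6, which MeI and K2CO3 methylate to 4-methoxy-3-(methoxymethoxy)-5-(3-methylbut-2-en-1-yl)benzaldehyde F7.
- Joining: Claisen–Schmidt condensation of the ketone and the aldehyde (KOH, EtOH) gives (2E)-3-[4-methoxy-3-(methoxymethoxy)-5-(3-methylbut-2-en-1-yl)phenyl]-1-[2,4,6-tris(methoxymethoxy)-3-(3-methylbut-2-en-1-yl)phenyl]prop-2-en-1-one F8. Conjugate reduction with [(Ph3P)CuH]6 and water, which leaves trisubstituted alkenes alone, returns to the route at 14.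

Step 1. The phloroglucinol nucleus may be alkylated more than once, or at carbon instead of oxygen, so that the mono-O4 ether is formed unselectively. The fallback sets out from 1 and makes O4 the only free phenol at the alkylation stage. TIPSCl (1.05 equiv), imidazole, DMF, 0 °C should silylate the single unchelated hydroxyl to give 1-{2,6-dihydroxy-4-[tri(propan-2-yl)silyloxy]phenyl}ethanone F9. NaH and MOMCl in THF at 0 °C then give 1-{2,6-bis(methoxymethoxy)-4-[tri(propan-2-yl)silyloxy]phenyl}ethanone F10. Bu4NF in THF frees 1-[4-hydroxy-2,6-bis(methoxymethoxy)phenyl]ethanone F11. Etherification with 2 under the conditions of step 1 (K2CO3, KI, CuI, acetone) rejoins the route at 4.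

Further compounds
F1 | step 10 | 4-{3-[4-hydroxy-3-(methoxymethoxy)-5-(3-methylbut-2-en-1-yl)phenyl]propanoyl}-3,5-bis(methoxymethoxy)-2-(3-methylbut-2-en-1-yl)phenyl 2,2-dimethylpropanoate | COCOc1cc(OC(=O)C(C)(C)C)c(CC=C(C)C)c(OCOC)c1C(=O)CCc1cc(CC=C(C)C)c(O)c(OCOC)c1
F2 | step 10 | 4-{3-[4-methoxy-3-(methoxymethoxy)-5-(3-methylbut-2-en-1-yl)phenyl]propanoyl}-3,5-bis(methoxymethoxy)-2-(3-methylbut-2-en-1-yl)phenyl 2,2-dimethylpropanoate | COCOc1cc(OC(=O)C(C)(C)C)c(CC=C(C)C)c(OCOC)c1C(=O)CCc1cc(CC=C(C)C)c(OC)c(OCOC)c1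
F3 | step 10 | 1-[4-hydroxy-2,6-bis(methoxymethoxy)-3-(3-methylbut-2-en-1-yl)phenyl]-3-[4-methoxy-3-(methoxymethoxy)-5-(3-methylbut-2-en-1-yl)phenyl]propan-1-one | COCOc1cc(O)c(CC=C(C)C)c(OCOC)c1C(=O)CCc1cc(CC=C(C)C)c(OC)c(OCOC)c1
F4 | step 9 | 1-[4-hydroxy-2,6-bis(methoxymethoxy)-3-(3-methylbut-2-en-1-yl)phenyl]ethanone | CC(=O)c1c(OCOC)cc(O)c(CC=C(C)C)c1OCOC
F5 | step 9 | 1-[2,4,6-tris(methoxymethoxy)-3-(3-methylbut-2-en-1-yl)phenyl]ethanone | CC(=O)c1c(OCOC)cc(OCOC)c(CC=C(C)C)c1OCOC
F6 | step 9 | 4-hydroxy-3-(methoxymethoxy)-5-(3-methylbut-2-en-1-yl)benzaldehyde | O=Cc1cc(CC=C(C)C)c(O)c(OCOC)c1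
F7 | step 9 | 4-methoxy-3-(methoxymethoxy)-5-(3-methylbut-2-en-1-yl)benzaldehyde | O=Cc1cc(CC=C(C)C)c(OC)c(OCOC)c1
F8 | step 9 | (2E)-3-[4-methoxy-3-(methoxymethoxy)-5-(3-methylbut-2-en-1-yl)phenyl]-1-[2,4,6-tris(methoxymethoxy)-3-(3-methylbut-2-en-1-yl)phenyl]prop-2-en-1-one | COCOc1cc(OCOC)c(CC=C(C)C)c(OCOC)c1C(=O)/C=C/c1cc(CC=C(C)C)c(OC)c(OCOC)c1
F9 | step 1 | 1-{2,6-dihydroxy-4-[tri(propan-2-yl)silyloxy]phenyl}ethanone | CC(=O)c1c(O)cc(O[Si](C(C)C)(C(C)C)C(C)C)cc1O
F10 | step 1 | 1-{2,6-bis(methoxymethoxy)-4-[tri(propan-2-yl)silyloxy]phenyl}ethanone | CC(=O)c1c(OCOC)cc(O[Si](C(C)C)(C(C)C)C(C)C)cc1OCOC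
F11 | step 1 | 1-[4-hydroxy-2,6-bis(methoxymethoxy)phenyl]ethanone | CC(=O)c1c(OCOC)cc(O)cc1OCOC
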